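**Strategy.** The route rests on cutting ring C of the flavonol into three pieces: chromenone C2 and C3 come from a terminal alkyne on benzofuran C4, chromenone C4 from carbon monoxide, and C4a, C8a and O1 from an ortho-iodophenol that already is ring A. One palladium-catalysed carbonylative coupling with amine-relayed 6-endo closure makes three bonds and the chromenone, so the crowded benzofuran C4, next to the C3 stereocentre, only has to carry a linear sp carbon. The alkyne partner is a trans-(2R,3S)-2-aryl-3-(silyloxymethyl)-4-ethynyl-2,3-dihydrobenzofuran made by enantioselective rhodium carbene C–H insertion. Its 7-oxygen carries the same 4-benzyloxy-3-methoxybenzyl group that supplies C2 and the aryl ring, which shortens the approach.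

Key step: step 12

Abbreviations: BMB = 4-(benzyloxy)-3-methoxybenzyl; TBS = tert-butyldimethylsilyl; Bn = benzyl.

Assumption: Rh2(S-PTTL)4 is taken to deliver the 2R series, by analogy with related benzylic ether insertions; should the sense be opposite, Rh2(R-PTTL)4 would be used with no other change.

**Step 1**
Reactants: 1 2-(2,3-dimethoxyphenyl)acetic acid
Product: 2 2-(6-bromo-2,3-dimethoxyphenyl)acetic acid
Conditions: NBS (1.05 equiv), MeCN, 0 °C to rt, dark
Reagents that add atoms: N-bromosuccinimide, O=C1CCC(=O)N1Br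
Why: Electrophilic aromatic bromination with NBS in acetonitrile should go para to the coplanar 3-methoxy group (C6), because the 2-methoxy group is twisted out of conjugation by its two ortho neighbours and C6 is also activated by the ortho CH2 group.

**Step 2**
Reactants: 2 2-(6-bromo-2,3-dimethoxyphenyl)acetic acid
Product: 4 methyl 2-(6-bromo-2,3-dihydroxyphenyl)acetate, via 2-(6-bromo-2,3-dihydroxyphenyl)acetic acid 3 (not isolated)
Conditions: BBr3 (4 equiv), CH2Cl2, −78 °C to rt; then MeOH, 0 °C to reflux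
Reagents that add atoms: methanol, CO
Why: BBr3 cleaves both aryl methyl ethers (Lewis acid ether cleavage) without touching the aryl bromide, and the methanol quench liberates HBr, which drives a Fischer esterification in excess methanol so that the open hydroxy ester and not the lactone is obtained.

**Step 3**
Reactants: 5 [4-(benzyloxy)-3-methoxyphenyl]methanol
Product: 6 1-(benzyloxy)-4-(chloromethyl)-2-methoxybenzene (BMB chloride)
Conditions: SOCl2 (1.2 equiv), CH2Cl2, 0 °C; used crude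
Reagents that add atoms: thionyl chloride, O=S(Cl)Cl
Why: Chlorodehydroxylation of an electron-rich benzylic alcohol with thionyl chloride is fast at 0 °C, and the crude chloride is used at once.

**Step 4**
Reactants: 4 methyl 2-(6-bromo-2,3-dihydroxyphenyl)acetate; 6 BMB chloride (2.3 equiv)
Product: 7 methyl 2-[2,3-bis(BMB-oxy)-6-bromophenyl]acetate
Conditions: K2CO3 (3 equiv), KI (0.1 equiv), DMF, rt to 40 °C, argon
Reagents that add atoms: none
Why: Double Williamson etherification of the catechol with a reactive benzylic chloride under carbonate base should work because the group on O2 is the future C2 and aryl ring while the identical group on O3 is a hydrogenolysable protecting group, so the two oxygens need not be told apart.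

**Step 5**
Reactants: 7 methyl 2-[2,3-bis(BMB-oxy)-6-bromophenyl]acetate
Product: 8 methyl 2-[2,3-bis(BMB-oxy)-6-bromophenyl]-2-diazoacetate
Conditions: p-ABSA (1.5 equiv), DBU (2 equiv), MeCN, 0 °C to rt
Reagents that add atoms: 4-acetamidobenzenesulfonyl azide, CC(=O)Nc1ccc(cc1)S(=O)(=O)N=[N+]=[N-]
Why: Regitz diazo transfer from the sulfonyl azide to the DBU enolate of the aryl acetate gives the donor/acceptor diazo ester.

**Step 6**
Reactants: 8 methyl 2-[2,3-bis(BMB-oxy)-6-bromophenyl]-2-diazoacetate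
Product: 9 methyl (2R,3S)-2-[4-(benzyloxy)-3-methoxyphenyl]-7-(BMB-oxy)-4-bromo-2,3-dihydro-1-benzofuran-3-carboxylate (cis)
Conditions: Rh2(S-PTTL)4 (dirhodium tetrakis[N-phthaloyl-(S)-tert-leucinate], 2 mol %), toluene, −60 °C
Reagents that add atoms: none
Why: The rhodium carbene inserts into a benzylic C–H bond of the O2 ether through a five-membered transition state (intramolecular 1,5 C–H insertion; the CH2 on O3 cannot reach), the chiral carboxylate ligands are expected to select the enantiotopic hydrogen that sets C2 as R, and the kinetic product is the cis ester (3S).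

**Step 7**
Reactants: 9 cis ester
Product: 10 methyl (2R,3R)-2-[4-(benzyloxy)-3-methoxyphenyl]-7-(BMB-oxy)-4-bromo-2,3-dihydro-1-benzofuran-3-carboxylate (trans)
Conditions: NaOMe (0.5 equiv), MeOH/THF, rt
Reagents that add atoms: none
Why: Methoxide epimerises C3 through the ester enolate to the more stable trans ester (3R), while C2 has no acidifying group and ring opening by β-elimination, the reverse of a 5-endo-trig closure, is stereoelectronically disfavoured.

**Step 8**
Reactants: 10 trans ester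
Product: 11 [(2R,3S)-2-[4-(benzyloxy)-3-methoxyphenyl]-7-(BMB-oxy)-4-bromo-2,3-dihydro-1-benzofuran-3-yl]methanol
Conditions: DIBAL-H (i-Bu2AlH, 2.5 equiv), CH2Cl2, −78 to 0 °C; Rochelle salt work-up
Reagents that add atoms: none
Why: DIBAL-H reduces the ester to the primary alcohol at low temperature without affecting the aryl bromide or the benzylic ethers, and neither stereocentre is involved.

**Step 9**
Reactants: 11 primary alcohol
Product: 12 {[(2R,3S)-2-[4-(benzyloxy)-3-methoxyphenyl]-7-(BMB-oxy)-4-bromo-2,3-dihydro-1-benzofuran-3-yl]methoxy}(tert-butyl)dimethylsilane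
Conditions: TBSCl (1.3 equiv), imidazole (2.5 equiv), DMF, rt
Reagents that add atoms: tert-butyldimethylsilyl chloride, CC(C)(C)[Si](C)(C)Cl
Why: Standard silylation of the primary alcohol (Corey conditions) gives an ether that tolerates amines, carbonate, palladium and CO at 120 °C, and DMDO.

**Step 10**
Reactants: 12 aryl bromide; 13 ethynyltrimethylsilane (1.5 equiv)
Product: 15 {[(2R,3S)-2-[4-(benzyloxy)-3-methoxyphenyl]-7-(BMB-oxy)-4-ethynyl-2,3-dihydro-1-benzofuran-3-yl]methoxy}(tert-butyl)dimethylsilane, via TMS-alkyne 14 (not isolated)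
Conditions: PdCl2(PhCN)2 (3 mol %), P(t-Bu)3·HBF4 (6 mol %), CuI (2 mol %), i-Pr2NH, dioxane, 45 °C; then K2CO3 (0.3 equiv), MeOH, rt
Reagents that add atoms: none
Why: Sonogashira coupling with the bulky electron-rich phosphine allows oxidative addition into the hindered, electron-rich aryl bromide at mild temperature, and carbonate in methanol then removes the alkynyl trimethylsilyl group selectively beside the alkyl TBS ether.

**Step 11**
Reactants: 16 3,5-bis(benzyloxy)phenol
Product: 17 3,5-bis(benzyloxy)-2-iodophenol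
Conditions: NIS (1.0 equiv), CH2Cl2, −20 to 0 °C
Reagents that add atoms: N-iodosuccinimide, O=C1CCC(=O)N1I
Why: Electrophilic iodination with NIS in a non-polar solvent should occur ortho to the free hydroxyl (two equivalent positions, each also para to a benzyloxy group) in preference to the more hindered position between the two benzyloxy groups.

**Step 12**
Reactants: 15 terminal alkyne; 17 3,5-bis(benzyloxy)-2-iodophenol (1.3 equiv); 18 carbon monoxide
Product: 21 5,7-bis(benzyloxy)-2-[(2R,3S)-2-[4-(benzyloxy)-3-methoxyphenyl]-7-(BMB-oxy)-3-(TBS-oxymethyl)-2,3-dihydro-1-benzofuran-4-yl]-4H-chromen-4-one, via hydroxyaryl ynone 19 (not isolated), via enaminone 20 (not isolated)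
Conditions: PdCl2(dppf) (5 mol %), CO (20 bar), Et2NH, 120 °C, autoclave
Reagents that add atoms: none
Why: Zerovalent palladium, formed in situ from PdCl2(dppf), inserts into the C–I bond of 17, CO insertion gives an aroylpalladium iodide, and transfer of the acetylide of 15 followed by reductive elimination gives ynone 19; this is the known carbonylative Sonogashira annulation of ortho-iodophenols with aryl alkynes to flavones. Diethylamine adds in conjugate fashion to 19 to give enaminone 20, and the phenol then replaces the amine by addition–elimination, so ring C closes in a formal 6-endo mode at the carbon that becomes chromenone C2. No stereocentre is created, and C2 and C3 of the dihydrobenzofuran carry no acidifying group under the amine conditions and should keep their configuration. The step needs 6-endo closure over 5-exo-dig aurone formation, which the amine relay secures because the β-carbon of 20 is its only electrophilic site. It also needs CO insertion before alkyne transfer, which the CO pressure and the slow direct coupling of the electron-rich, doubly ortho-substituted arylpalladium favour. The hindered benzofuran C4 carries only a linear alkyne while the bonds form, so no biaryl-type coupling next to C3 is required.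

**Step 13**
Reactants: 21 flavone
Product: 23 5,7-bis(benzyloxy)-3-hydroxy-2-[(2R,3S)-2-[4-(benzyloxy)-3-methoxyphenyl]-7-(BMB-oxy)-3-(TBS-oxymethyl)-2,3-dihydro-1-benzofuran-4-yl]-4H-chromen-4-one, via flavone epoxide 22 (not isolated)
Conditions: DMDO (ca. 0.08 M in acetone, 3 equiv), CH2Cl2, 0 °C to rt; then p-TsOH·H2O (5 mol %), CH2Cl2, 0 °C
Reagents that add atoms: dimethyldioxirane, CC1(C)OO1
Why: DMDO epoxidises the C2=C3 enol ether double bond of the flavone (dioxirane epoxidation), and catalytic acid opens the epoxide at C2 with loss of the C3 proton to give the 3-hydroxyflavone, a sequence established for benzyl-protected flavones.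

**Step 14**
Reactants: 23 silyl-protected flavonol
Product: 24 5,7-bis(benzyloxy)-3-hydroxy-2-[(2R,3S)-2-[4-(benzyloxy)-3-methoxyphenyl]-7-(BMB-oxy)-3-(hydroxymethyl)-2,3-dihydro-1-benzofuran-4-yl]-4H-chromen-4-one
Conditions: HF·pyridine, pyridine/THF, 0 °C to rt
Reagents that add atoms: none
Why: Fluoride-mediated desilylation buffered with pyridine is selective for the Si–O bond and leaves the benzylic ethers, the flavonol and both stereocentres untouched.

**Step 15**
Reactants: 24 benzyl-protected flavonol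
Product: 25 3,5,7-trihydroxy-2-[(2R,3S)-7-hydroxy-2-(4-hydroxy-3-methoxyphenyl)-3-(hydroxymethyl)-2,3-dihydro-1-benzofuran-4-yl]-4H-chromen-4-one
Conditions: H2 (1 atm), Pd/C (10 %), EtOAc/MeOH, rt
Reagents that add atoms: none
Why: Hydrogenolysis over Pd/C cleaves the four aryl benzyl ethers and the BMB ether quickly at 1 atm, whereas the cyclic benzylic C2–O1 bond and the flavonol double bond react far more slowly, so the reaction is stopped at full debenzylation and the configuration at C2 and C3 is retained.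

**Compound list**

1 | 2-(2,3-dimethoxyphenyl)acetic acid | COc1cccc(CC(=O)O)c1OC | starting material
2 | 2-(6-bromo-2,3-dimethoxyphenyl)acetic acid | COc1ccc(Br)c(CC(=O)O)c1OC | intermediate
3 | 2-(6-bromo-2,3-dihydroxyphenyl)acetic acid (not isolated) | OC(=O)Cc1c(Br)ccc(O)c1O | intermediate
4 | methyl 2-(6-bromo-2,3-dihydroxyphenyl)acetate | COC(=O)Cc1c(Br)ccc(O)c1O | intermediate
5 | [4-(benzyloxy)-3-methoxyphenyl]methanol | COc1cc(CO)ccc1OCc1ccccc1 | starting material
6 | 1-(benzyloxy)-4-(chloromethyl)-2-methoxybenzene | COc1cc(CCl)ccc1OCc1ccccc1 | intermediate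
7 | methyl 2-(2,3-bis{[4-(benzyloxy)-3-methoxybenzyl]oxy}-6-bromophenyl)acetate | COC(=O)Cc1c(Br)ccc(OCc2ccc(OCc3ccccc3)c(OC)c2)c1OCc1ccc(OCc2ccccc2)c(OC)c1 | intermediate
8 | methyl 2-(2,3-bis{[4-(benzyloxy)-3-methoxybenzyl]oxy}-6-bromophenyl)-2-diazoacetate | COC(=O)C(=[N+]=[N-])c1c(Br)ccc(OCc2ccc(OCc3ccccc3)c(OC)c2)c1OCc1ccc(OCc2ccccc2)c(OC)c1 | intermediate
9 | methyl (2R,3S)-2-[4-(benzyloxy)-3-methoxyphenyl]-7-{[4-(benzyloxy)-3-methoxybenzyl]oxy}-4-bromo-2,3-dihydro-1-benzofuran-3-carboxylate (cis) | COc1cc([C@@H]2Oc3c(OCc4ccc(OCc5ccccc5)c(OC)c4)ccc(Br)c3[C@@H]2C(=O)OC)ccc1OCc1ccccc1 | intermediate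
10 | methyl (2R,3R)-2-[4-(benzyloxy)-3-methoxyphenyl]-7-{[4-(benzyloxy)-3-methoxybenzyl]oxy}-4-bromo-2,3-dihydro-1-benzofuran-3-carboxylate (trans) | COc1cc([C@@H]2Oc3c(OCc4ccc(OCc5ccccc5)c(OC)c4)ccc(Br)c3[C@H]2C(=O)OC)ccc1OCc1ccccc1 | intermediate
11 | [(2R,3S)-2-[4-(benzyloxy)-3-methoxyphenyl]-7-{[4-(benzyloxy)-3-methoxybenzyl]oxy}-4-bromo-2,3-dihydro-1-benzofuran-3-yl]methanol | COc1cc([C@@H]2Oc3c(OCc4ccc(OCc5ccccc5)c(OC)c4)ccc(Br)c3[C@H]2CO)ccc1OCc1ccccc1 | intermediate
12 | {[(2R,3S)-2-[4-(benzyloxy)-3-methoxyphenyl]-7-{[4-(benzyloxy)-3-methoxybenzyl]oxy}-4-bromo-2,3-dihydro-1-benzofuran-3-yl]methoxy}(tert-butyl)dimethylsilane | COc1cc([C@@H]2Oc3c(OCc4ccc(OCc5ccccc5)c(OC)c4)ccc(Br)c3[C@H]2CO[Si](C)(C)C(C)(C)C)ccc1OCc1ccccc1 | intermediate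
13 | ethynyltrimethylsilane | C#C[Si](C)(C)C | starting material
14 | {[(2R,3S)-2-[4-(benzyloxy)-3-methoxyphenyl]-7-{[4-(benzyloxy)-3-methoxybenzyl]oxy}-4-[(trimethylsilyl)ethynyl]-2,3-dihydro-1-benzofuran-3-yl]methoxy}(tert-butyl)dimethylsilane (not isolated) | COc1cc([C@@H]2Oc3c(OCc4ccc(OCc5ccccc5)c(OC)c4)ccc(C#C[Si](C)(C)C)c3[C@H]2CO[Si](C)(C)C(C)(C)C)ccc1OCc1ccccc1 | intermediate
15 | {[(2R,3S)-2-[4-(benzyloxy)-3-methoxyphenyl]-7-{[4-(benzyloxy)-3-methoxybenzyl]oxy}-4-ethynyl-2,3-dihydro-1-benzofuran-3-yl]methoxy}(tert-butyl)dimethylsilane | COc1cc([C@@H]2Oc3c(OCc4ccc(OCc5ccccc5)c(OC)c4)ccc(C#C)c3[C@H]2CO[Si](C)(C)C(C)(C)C)ccc1OCc1ccccc1 | intermediate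
16 | 3,5-bis(benzyloxy)phenol | Oc1cc(OCc2ccccc2)cc(OCc2ccccc2)c1 | starting material
17 | 3,5-bis(benzyloxy)-2-iodophenol | Oc1cc(OCc2ccccc2)cc(OCc2ccccc2)c1I | intermediate
18 | carbon monoxide | [C-]#[O+] | starting material
19 | 1-[2,4-bis(benzyloxy)-6-hydroxyphenyl]-3-[(2R,3S)-2-[4-(benzyloxy)-3-methoxyphenyl]-7-{[4-(benzyloxy)-3-methoxybenzyl]oxy}-3-({[tert-butyl(dimethyl)silyl]oxy}methyl)-2,3-dihydro-1-benzofuran-4-yl]prop-2-yn-1-one (not isolated) | COc1cc([C@@H]2Oc3c(OCc4ccc(OCc5ccccc5)c(OC)c4)ccc(C#CC(=O)c4c(O)cc(OCc5ccccc5)cc4OCc4ccccc4)c3[C@H]2CO[Si](C)(C)C(C)(C)C)ccc1OCc1ccccc1 | intermediate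
20 | 1-[2,4-bis(benzyloxy)-6-hydroxyphenyl]-3-(diethylamino)-3-[(2R,3S)-2-[4-(benzyloxy)-3-methoxyphenyl]-7-{[4-(benzyloxy)-3-methoxybenzyl]oxy}-3-({[tert-butyl(dimethyl)silyl]oxy}methyl)-2,3-dihydro-1-benzofuran-4-yl]prop-2-en-1-one, alkene geometry open (not isolated) | COc1cc([C@@H]2Oc3c(OCc4ccc(OCc5ccccc5)c(OC)c4)ccc(C(=CC(=O)c4c(O)cc(OCc5ccccc5)cc4OCc4ccccc4)N(CC)CC)c3[C@H]2CO[Si](C)(C)C(C)(C)C)ccc1OCc1ccccc1 | intermediate
21 | 5,7-bis(benzyloxy)-2-[(2R,3S)-2-[4-(benzyloxy)-3-methoxyphenyl]-7-{[4-(benzyloxy)-3-methoxybenzyl]oxy}-3-({[tert-butyl(dimethyl)silyl]oxy}methyl)-2,3-dihydro-1-benzofuran-4-yl]-4H-chromen-4-one | COc1cc([C@@H]2Oc3c(OCc4ccc(OCc5ccccc5)c(OC)c4)ccc(-c4cc(=O)c5c(OCc6ccccc6)cc(OCc6ccccc6)cc5o4)c3[C@H]2CO[Si](C)(C)C(C)(C)C)ccc1OCc1ccccc1 | intermediate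
22 | 2,3-epoxide of 21: 4,6-bis(benzyloxy)-1a-[(2R,3S)-2-[4-(benzyloxy)-3-methoxyphenyl]-7-{[4-(benzyloxy)-3-methoxybenzyl]oxy}-3-({[tert-butyl(dimethyl)silyl]oxy}methyl)-2,3-dihydro-1-benzofuran-4-yl]-1a,7a-dihydro-7H-oxireno[2,3-b]chromen-7-one, both epoxide faces (not isolated) | COc1cc([C@@H]2Oc3c(OCc4ccc(OCc5ccccc5)c(OC)c4)ccc(C45OC4C(=O)c4c(OCc6ccccc6)cc(OCc6ccccc6)cc4O5)c3[C@H]2CO[Si](C)(C)C(C)(C)C)ccc1OCc1ccccc1 | intermediate
23 | 5,7-bis(benzyloxy)-3-hydroxy-2-[(2R,3S)-2-[4-(benzyloxy)-3-methoxyphenyl]-7-{[4-(benzyloxy)-3-methoxybenzyl]oxy}-3-({[tert-butyl(dimethyl)silyl]oxy}methyl)-2,3-dihydro-1-benzofuran-4-yl]-4H-chromen-4-one | COc1cc([C@@H]2Oc3c(OCc4ccc(OCc5ccccc5)c(OC)c4)ccc(-c4oc5cc(OCc6ccccc6)cc(OCc6ccccc6)c5c(=O)c4O)c3[C@H]2CO[Si](C)(C)C(C)(C)C)ccc1OCc1ccccc1 | intermediate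
24 | 5,7-bis(benzyloxy)-3-hydroxy-2-[(2R,3S)-2-[4-(benzyloxy)-3-methoxyphenyl]-7-{[4-(benzyloxy)-3-methoxybenzyl]oxy}-3-(hydroxymethyl)-2,3-dihydro-1-benzofuran-4-yl]-4H-chromen-4-one | COc1cc([C@@H]2Oc3c(OCc4ccc(OCc5ccccc5)c(OC)c4)ccc(-c4oc5cc(OCc6ccccc6)cc(OCc6ccccc6)c5c(=O)c4O)c3[C@H]2CO)ccc1OCc1ccccc1 | intermediate
25 | 3,5,7-trihydroxy-2-[(2R,3S)-7-hydroxy-2-(4-hydroxy-3-methoxyphenyl)-3-(hydroxymethyl)-2,3-dihydro-1-benzofuran-4-yl]-4H-chromen-4-one | COc1cc([C@@H]2Oc3c(O)ccc(-c4oc5cc(O)cc(O)c5c(=O)c4O)c3[C@H]2CO)ccc1O | target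

**Step count.** Total: 15 steps. Longest linear sequence: 13 steps (1, 2, 4–10, 12–15).

**Steps most likely to fail**

1. Step 12. Oxidative addition into the hindered, electron-rich C–I bond may be slow, so that protodeiodination, CO-free alkynylation leading to a benzofuran, or 5-exo closure compete.
Fallback without palladium or CO, setting out from 16 and 15 and returning at 19, then through 20 to 21. Phenol 16 is ortho-formylated (MgCl2, Et3N, paraformaldehyde, MeCN, reflux) to 2,4-bis(benzyloxy)-6-hydroxybenzaldehyde F1. F1 is converted to its lithium phenoxide (LiHMDS, THF, −78 °C) and treated with the lithium acetylide of 15 (LiHMDS, THF, −78 to 0 °C) to give the propargylic alcohol F2, formed as both carbinol epimers. MnO2 in CH2Cl2 oxidises it to ynone 19. Et2NH in EtOH at rt then gives enaminone 20 and, by 6-endo addition–elimination, flavone 21.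

2. Step 6. The twisted, doubly ortho-substituted carbene may insert with poor enantio- or diastereocontrol.
Fallback by resolution, setting out from 8 and returning at 10. Achiral Rh2(OAc)4 in CH2Cl2 at rt gives the racemic cis ester F3. NaOMe in MeOH epimerises it to the racemic trans ester F4. Preparative chromatography on a chiral stationary phase (amylose or cellulose carbamate) then separates the enantiomers and delivers 10.

3. Step 13. DMDO may attack the electron-rich rings or benzylic ether C–H bonds before epoxidation of the electron-poor C2=C3 bond is complete.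
Fallback by C3 metalation, setting out from 21 and returning at 23. LDA in THF at −78 °C deprotonates chromenone C3 and B(OMe)3 traps the anion as the dimethyl flavon-3-ylboronate F5. H2O2/AcOH then oxidises the C–B bond to the C3 hydroxyl of 23.

**Further compounds**

F1 | step 12 | 2,4-bis(benzyloxy)-6-hydroxybenzaldehyde | O=Cc1c(O)cc(OCc2ccccc2)cc1OCc1ccccc1
F2 | step 12 | 3,5-bis(benzyloxy)-2-{1-hydroxy-3-[(2R,3S)-2-[4-(benzyloxy)-3-methoxyphenyl]-7-{[4-(benzyloxy)-3-methoxybenzyl]oxy}-3-({[tert-butyl(dimethyl)silyl]oxy}methyl)-2,3-dihydro-1-benzofuran-4-yl]prop-2-yn-1-yl}phenol, both carbinol epimers | COc1cc([C@@H]2Oc3c(OCc4ccc(OCc5ccccc5)c(OC)c4)ccc(C#CC(O)c4c(O)cc(OCc5ccccc5)cc4OCc4ccccc4)c3[C@H]2CO[Si](C)(C)C(C)(C)C)ccc1OCc1ccccc1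
F3 | step 6 | racemic cis ester, methyl (2R,3S)- and (2S,3R)-2-[4-(benzyloxy)-3-methoxyphenyl]-7-{[4-(benzyloxy)-3-methoxybenzyl]oxy}-4-bromo-2,3-dihydro-1-benzofuran-3-carboxylate | COc1cc([C@@H]2Oc3c(OCc4ccc(OCc5ccccc5)c(OC)c4)ccc(Br)c3[C@@H]2C(=O)OC)ccc1OCc1ccccc1.COc1cc([C@H]2Oc3c(OCc4ccc(OCc5ccccc5)c(OC)c4)ccc(Br)c3[C@H]2C(=O)OC)ccc1OCc1ccccc1
F4 | step 6 | racemic trans ester, methyl (2R,3R)- and (2S,3S)-2-[4-(benzyloxy)-3-methoxyphenyl]-7-{[4-(benzyloxy)-3-methoxybenzyl]oxy}-4-bromo-2,3-dihydro-1-benzofuran-3-carboxylate | COc1cc([C@@H]2Oc3c(OCc4ccc(OCc5ccccc5)c(OC)c4)ccc(Br)c3[C@H]2C(=O)OC)ccc1OCc1ccccc1.COc1cc([C@H]2Oc3c(OCc4ccc(OCc5ccccc5)c(OC)c4)ccc(Br)c3[C@@H]2C(=O)OC)ccc1OCc1ccccc1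
F5 | step 13 | dimethyl {5,7-bis(benzyloxy)-2-[(2R,3S)-2-[4-(benzyloxy)-3-methoxyphenyl]-7-{[4-(benzyloxy)-3-methoxybenzyl]oxy}-3-({[tert-butyl(dimethyl)silyl]oxy}methyl)-2,3-dihydro-1-benzofuran-4-yl]-4-oxo-4H-chromen-3-yl}boronate | COc1cc([C@@H]2Oc3c(OCc4ccc(OCc5ccccc5)c(OC)c4)ccc(-c4oc5cc(OCc6ccccc6)cc(OCc6ccccc6)c5c(=O)c4B(OC)OC)c3[C@H]2CO[Si](C)(C)C(C)(C)C)ccc1OCc1ccccc1
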